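**Plan**

- Hypophaol is (S)-1-(3,4-dimethoxyphenyl)-3-(2,4,6-trimethoxyphenyl)propan-2-ol: ring A (trimethoxyphenyl) sits on C1, C2 is the carbinol, ring B (dimethoxyphenyl, C1' to C6', C1' bonded to C3) sits on C3.
- Enabling feature: the two methoxy-bearing carbons of ring B (C3', C4') are neighbours, so C2'–C3'–C4'–C5' is the chain of symmetric 2,3-dimethoxybuta-1,3-diene and C1'/C6' are the carbons of a terminal alkyne. Before ring B exists the C3 arm is a propargyl group, clearly different from the ring A benzyl arm.
- Retrosynthesis cuts, in order: the O–Si bond; ring B at C1'–C2' and C5'–C6' (two hydrogens added back); C3–C1' (acetylide plus epoxide); ring A–C1 (aryl Grignard reagent plus epichlorohydrin).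
- Forward: the ring A Grignard reagent opens (R)-epichlorohydrin; the chlorohydrin goes through its epoxide to the pent-4-yn-2-ol; silylation; cobalt-catalysed (4+2) cycloaddition builds ring B as its 1,4-dihydro form; dehydrogenation; desilylation.
- Stereochemistry: C2 is the stereocentre of (R)-epichlorohydrin. Its C–O bond is never broken, and the descriptor becomes S only because the ranking of the two carbon arms changes.

Key step: step 4

Remark on the chemistry: diene 9 is an acid-sensitive bis-enol ether, so it is taken into step 5 as the crude residue after filtration through basic alumina, without chromatography on silica.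

**Step 1**
Reactants: 1 2-bromo-1,3,5-trimethoxybenzene; 2 (R)-epichlorohydrin
Product: 4 (R)-1-chloro-3-(2,4,6-trimethoxyphenyl)propan-2-ol, via arylmagnesium bromide 3 (not isolated)
Conditions: Mg turnings, THF, reflux (I2 crystal to start); then CuI (10 mol%), 2, THF, −40 to 0 °C; aq. NH4Cl
Reagents that add atoms: none
Why: Copper-catalysed Grignard opening of a terminal epoxide, in which the arylcopper species from 3 and CuI attacks the unsubstituted epoxide carbon of 2 in an SN2 manner faster than it displaces chloride, and because the C–O bond at the epichlorohydrin stereocentre is not involved the (R) configuration is carried into 4.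

**Step 2**
Reactants: 4 (R)-1-chloro-3-(2,4,6-trimethoxyphenyl)propan-2-ol
Product: 6 (S)-1-(2,4,6-trimethoxyphenyl)pent-4-yn-2-ol, via epoxide 5 (not isolated)
Conditions: LiC≡CH·H2NCH2CH2NH2 (3 equiv), DMSO, 0 °C to rt; then H2O
Reagents that add atoms: lithium acetylide–ethylenediamine complex, [Li+].[C-]#C.NCCN
Why: Intramolecular Williamson epoxide closure followed by SN2 alkynylation of a terminal epoxide, in which the first equivalent of acetylide deprotonates the hydroxyl, the alkoxide displaces the neighbouring chloride to give 5 and a second equivalent attacks the epoxide CH2 in DMSO, so the C2–O bond stays intact and the descriptor changes from R to S only through the new ranking of the arms.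

**Step 3**
Reactants: 6 (S)-1-(2,4,6-trimethoxyphenyl)pent-4-yn-2-ol
Product: 7 (S)-tert-butyldimethyl{[1-(2,4,6-trimethoxyphenyl)pent-4-yn-2-yl]oxy}silane
Conditions: TBSCl, imidazole, DMF, rt
Reagents that add atoms: tert-butyldimethylsilyl chloride (TBSCl), CC(C)(C)[Si](C)(C)Cl
Why: Imidazole-promoted silylation of a secondary alcohol masks the hydroxyl against the Lewis-acidic zinc salts of step 4 and the quinone of step 5 and does not touch the stereocentre.

**Step 4**
Reactants: 7 (S)-tert-butyldimethyl{[1-(2,4,6-trimethoxyphenyl)pent-4-yn-2-yl]oxy}silane; 8 2,3-dimethoxybuta-1,3-diene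
Product: 9 (S)-tert-butyl{[1-(4,5-dimethoxycyclohexa-1,4-dien-1-yl)-3-(2,4,6-trimethoxyphenyl)propan-2-yl]oxy}dimethylsilane
Conditions: CoBr2(dppe) (10 mol%; dppe = 1,2-bis(diphenylphosphino)ethane), Zn powder (20 mol%), ZnI2 (20 mol%), 8 (3 equiv), CH2Cl2, rt; filtration through basic alumina
Reagents that add atoms: none
Why: Zn reduces the divalent cobalt of CoBr2(dppe) to monovalent cobalt and ZnI2 removes halide, so a cationic diphosphine cobalt centre binds the s-cis diene 8 and the terminal alkyne of 7; oxidative cyclisation forms the first C–C bond and a trivalent cobaltacycle, and reductive elimination forms the second C–C bond and releases the cyclohexa-1,4-diene. The closest known reaction type is the cobalt-catalysed neutral Diels–Alder reaction of unactivated terminal alkynes with 2,3-dialkyl and 2-oxygenated buta-1,3-dienes, to which 8 adds only a second enol-ether oxygen. Ring B, a six-membered carbocycle, is closed by intermolecular (4+2) annulation in which the internal alkyne carbon (C1') bonds to one diene terminus (C2') and the terminal alkyne carbon (C6') to the other (C5'). No stereocentre is formed, and the silyloxy-bearing C2, one CH2 away from the alkyne, takes no part in any bond change. The step needs chemoselectivity for cross-cycloaddition over alkyne cyclotrimerisation and diene oligomerisation, which the chelating dppe ligand and the threefold excess of diene should provide; regioselectivity is not an issue because 8 is symmetric and both orientations give the same 4,5-dimethoxy pattern.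

**Step 5**
Reactants: 9 (S)-tert-butyl{[1-(4,5-dimethoxycyclohexa-1,4-dien-1-yl)-3-(2,4,6-trimethoxyphenyl)propan-2-yl]oxy}dimethylsilane
Product: 10 (S)-tert-butyl{[1-(3,4-dimethoxyphenyl)-3-(2,4,6-trimethoxyphenyl)propan-2-yl]oxy}dimethylsilane
Conditions: DDQ (1.05 equiv), toluene, 0 °C to rt; aq. NaHCO3 wash
Reagents that add atoms: none
Why: Dehydrogenative aromatisation with DDQ, in which hydride abstraction from a doubly allylic, oxygen-stabilised CH2 of the cyclohexa-1,4-diene and proton loss are driven by the gain of aromaticity and should be far faster than oxidation at the benzylic CH2 groups, so one equivalent at low temperature should convert only the diene ring into ring B.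

**Step 6**
Reactants: 10 (S)-tert-butyl{[1-(3,4-dimethoxyphenyl)-3-(2,4,6-trimethoxyphenyl)propan-2-yl]oxy}dimethylsilane
Product: 11 hypophaol, (S)-1-(3,4-dimethoxyphenyl)-3-(2,4,6-trimethoxyphenyl)propan-2-ol
Conditions: Bu4NF, THF, 0 °C to rt
Reagents that add atoms: none
Why: Fluoride-induced desilylation, driven by the strong Si–F bond, cleaves the O–Si bond and not the C2–O bond, so the (S) configuration is retained and the aryl methyl ethers are untouched.

**Compound list**

1 | 2-bromo-1,3,5-trimethoxybenzene | COc1cc(OC)c(Br)c(OC)c1 | starting material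
2 | (R)-epichlorohydrin, (R)-2-(chloromethyl)oxirane | ClC[C@H]1CO1 | starting material
3 | (2,4,6-trimethoxyphenyl)magnesium bromide | COc1cc(OC)c([Mg]Br)c(OC)c1 | intermediate (not isolated)
4 | (R)-1-chloro-3-(2,4,6-trimethoxyphenyl)propan-2-ol | COc1cc(OC)c(C[C@@H](O)CCl)c(OC)c1 | intermediate
5 | (R)-2-(2,4,6-trimethoxybenzyl)oxirane | COc1cc(OC)c(C[C@@H]2CO2)c(OC)c1 | intermediate (not isolated)
6 | (S)-1-(2,4,6-trimethoxyphenyl)pent-4-yn-2-ol | COc1cc(OC)c(C[C@@H](O)CC#C)c(OC)c1 | intermediate
7 | (S)-tert-butyldimethyl{[1-(2,4,6-trimethoxyphenyl)pent-4-yn-2-yl]oxy}silane | COc1cc(OC)c(C[C@@H](O[Si](C)(C)C(C)(C)C)CC#C)c(OC)c1 | intermediate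
8 | 2,3-dimethoxybuta-1,3-diene | COC(=C)C(=C)OC | starting material
9 | (S)-tert-butyl{[1-(4,5-dimethoxycyclohexa-1,4-dien-1-yl)-3-(2,4,6-trimethoxyphenyl)propan-2-yl]oxy}dimethylsilane | COc1cc(OC)c(C[C@@H](O[Si](C)(C)C(C)(C)C)CC2=CCC(OC)=C(OC)C2)c(OC)c1 | intermediate
10 | (S)-tert-butyl{[1-(3,4-dimethoxyphenyl)-3-(2,4,6-trimethoxyphenyl)propan-2-yl]oxy}dimethylsilane | COc1cc(OC)c(C[C@@H](O[Si](C)(C)C(C)(C)C)Cc2ccc(OC)c(OC)c2)c(OC)c1 | intermediate
11 | hypophaol, (S)-1-(3,4-dimethoxyphenyl)-3-(2,4,6-trimethoxyphenyl)propan-2-ol | COc1cc(OC)c(C[C@@H](O)Cc2ccc(OC)c(OC)c2)c(OC)c1 | target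

**Count**

Total steps: 6. Longest linear sequence: 6 steps (1 to 11); 2 and 8 are bought and enter in steps 1 and 4.

**Steps most likely to fail**

1. Step 4 (key step). What may go wrong: cyclotrimerisation of the alkyne or ZnI2-induced oligomerisation of the electron-rich diene outpaces the cross-cycloaddition, or the hindered, oxygen-rich substrate slows the catalyst. Fallback: form the C3–C1' bond by ionic epoxide opening with a ready-made ring B. Setting out from chlorohydrin 4, K2CO3 in MeOH closes the epoxide 5, which is isolated. 4-Bromo-1,2-dimethoxybenzene and Mg in THF give (3,4-dimethoxyphenyl)magnesium bromide F1, which with CuI (10 mol%) at −40 to 0 °C should open 5 at its CH2 terminus. This gives hypophaol directly, so the route is rejoined at 11, with the stereocentre again inherited from 2.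

2. Step 1. What may go wrong: the doubly ortho-substituted Grignard reagent attacks sluggishly, so that halide exchange, opening of the epoxide by bromide or attack at the C–Cl carbon compete. Fallback: build the chain first as an aldehyde and set C2 by catalyst control. Setting out from 1 (through its Grignard reagent 3), allyl bromide should give 2-allyl-1,3,5-trimethoxybenzene F2. Lemieux–Johnson cleavage (OsO4 cat., NaIO4, 2,6-lutidine, dioxane–H2O) gives 2-(2,4,6-trimethoxyphenyl)acetaldehyde F3, which is used at once. Enantioselective propargylation with allenylboronic acid pinacol ester under a 3,3'-bis(2,4,6-triisopropylphenyl)-BINOL phosphoric acid (the antipode that delivers the (S)-alcohol; toluene, low temperature, molecular sieves) gives the alkynol and rejoins the route at 6.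

3. Step 2. What may go wrong: in strongly basic DMSO the terminal alkyne isomerises to an allene or internal alkyne, or the epoxide eliminates to the allylic alcohol before it is opened. Fallback: Lewis-acid-assisted opening with a capped acetylide at low temperature. Setting out from 4, K2CO3 in MeOH gives 5 (isolated). Commercial lithium (trimethylsilyl)acetylide with BF3·OEt2 in THF at −78 °C should give (R)-1-(2,4,6-trimethoxyphenyl)-5-(trimethylsilyl)pent-4-yn-2-ol F4, which has the same spatial arrangement as 6; the descriptor reads R because the silylated arm outranks the benzyl arm. K2CO3 in MeOH then removes the C-silyl group and the route is rejoined at 6.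

**Further compounds**

F1 | step 4 | (3,4-dimethoxyphenyl)magnesium bromide | COc1ccc([Mg]Br)cc1OC
F2 | step 1 | 2-allyl-1,3,5-trimethoxybenzene | C=CCc1c(OC)cc(OC)cc1OC
F3 | step 1 | 2-(2,4,6-trimethoxyphenyl)acetaldehyde | COc1cc(OC)c(CC=O)c(OC)c1
F4 | step 2 | (R)-1-(2,4,6-trimethoxyphenyl)-5-(trimethylsilyl)pent-4-yn-2-ol | COc1cc(OC)c(C[C@@H](O)CC#C[Si](C)(C)C)c(OC)c1
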